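**Retrosynthetic overview**

- The route rests on the single cyclohexene ring and its cis-1,3 pair: the C1 oxygen and the C3 bromine sit on the same face across the C2 methylene, with C3 next to the quaternary C4 (numbering: C1 CHOAc, C2 CH2, C3 CHBr, C4 CMe2, C5=C6, side chain C7 CHBr and C8 CH2Cl).
- End game: C7–Br from a C7 alcohol with inversion; that alcohol from CBS reduction of a chloroacetyl enone; the C6–C7 bond from an alkenylmagnesium (ex C6–I) and a chloro Weinreb amide. The acetate goes on after the organomagnesium step, because an ester would not survive it.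
- Key disconnection: C1–C2 and C3–Br are made in one operation by TiBr4 opening of a (2S,4S)-pentanediol acetal onto a terminal vinyl group. This closes the only ring and sets C1 and C3.
- The acetal comes from (2E)-2-iodo-4,4-dimethylhexa-2,5-dienal. Its alkene geometry is fixed by syn-hydrostannation and iododestannylation of an ynoate built from 2,2-dimethylbut-3-en-1-ol (Corey–Fuchs, methyl chloroformate).

Key step: step 9

Remark: the target numbering above is used in the explanations; systematic names of intermediates carry their own locants.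

**Route**

Step 1
Reactants: 1 2,2-dimethylbut-3-en-1-ol
Product: 2 2,2-dimethylbut-3-enal
Conditions: Dess–Martin periodinane, NaHCO3, CH2Cl2, 0 °C to rt; washed and dried solution used directly
Reagents that add atoms: none
Why: Dess–Martin oxidation of a neopentylic primary alcohol should give the non-enolisable aldehyde without touching the vinyl group, and keeping it in solution avoids loss of the volatile product.

Step 2
Reactants: 2 2,2-dimethylbut-3-enal
Product: 3 1,1-dibromo-3,3-dimethylpenta-1,4-diene
Conditions: CBr4 (2 equiv), PPh3 (4 equiv), CH2Cl2, 0 °C; pentane trituration and filtration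
Reagents that add atoms: carbon tetrabromide, BrC(Br)(Br)Br
Why: Corey–Fuchs dibromo-olefination by the ylide Ph3P=CBr2 is reliable for hindered, non-enolisable aldehydes and gives a product that is no longer volatile.

Step 3
Reactants: 3 1,1-dibromo-3,3-dimethylpenta-1,4-diene; 4 methyl chloroformate
Product: 6 methyl 4,4-dimethylhex-5-en-2-ynoate, via lithium acetylide 5 (not isolated)
Conditions: n-BuLi (2.1 equiv), THF, −78 °C to 0 °C; then ClCO2Me, −78 °C to 0 °C
Reagents that add atoms: methyl chloroformate 4, COC(Cl)=O
Why: In the second stage of the Corey–Fuchs sequence, bromine–lithium exchange and a Fritsch–Buttenberg–Wiechell 1,2-hydrogen shift give the lithium acetylide, which is C-acylated by the chloroformate to the ynoate.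

Step 4
Reactants: 6 methyl 4,4-dimethylhex-5-en-2-ynoate
Product: 7 methyl (2E)-4,4-dimethyl-2-(tributylstannyl)hexa-2,5-dienoate
Conditions: Bu3SnH (1.1 equiv, slow addition), Pd(PPh3)4 (2 mol %), THF, 0 °C to rt
Reagents that add atoms: tributyltin hydride, CCCC[SnH](CCCC)CCCC
Why: Pd(PPh3)4-catalysed hydrostannation of an ynoate is a syn addition that places tin on the carbon next to the ester and away from the quaternary centre, so the ester carbon and C4 end up cis as the later ring requires; the isolated vinyl group is inert to zerovalent palladium and tin hydride.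

Step 5
Reactants: 7 methyl (2E)-4,4-dimethyl-2-(tributylstannyl)hexa-2,5-dienoate
Product: 8 methyl (2E)-2-iodo-4,4-dimethylhexa-2,5-dienoate
Conditions: I2 (1.05 equiv), CH2Cl2, 0 °C, dark; aq. Na2S2O3
Reagents that add atoms: iodine, II
Why: Iododestannylation is an ipso substitution that proceeds with retention of alkene geometry, and the alkenyl–tin bond reacts far faster with iodine than the terminal vinyl group does.

Step 6
Reactants: 8 methyl (2E)-2-iodo-4,4-dimethylhexa-2,5-dienoate
Product: 9 (2E)-2-iodo-4,4-dimethylhexa-2,5-dien-1-ol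
Conditions: i-Bu2AlH (2.3 equiv), CH2Cl2, −78 °C; aq. potassium sodium tartrate
Reagents that add atoms: none
Why: 1,2-Reduction of the enoate by i-Bu2AlH at low temperature gives the allylic alcohol and leaves the alkenyl iodide and the alkene geometry untouched.

Step 7
Reactants: 9 (2E)-2-iodo-4,4-dimethylhexa-2,5-dien-1-ol
Product: 10 (2E)-2-iodo-4,4-dimethylhexa-2,5-dienal
Conditions: Dess–Martin periodinane, NaHCO3, CH2Cl2, 0 °C, dark; used at once
Reagents that add atoms: none
Why: Buffered Dess–Martin oxidation of an allylic alcohol is neutral and fast, so the enal with the formyl group cis to the tertiary carbon should form without geometric isomerisation.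

Step 8
Reactants: 10 (2E)-2-iodo-4,4-dimethylhexa-2,5-dienal; 11 (2S,4S)-pentane-2,4-diol
Product: 12 (4S,6S)-2-[(1E)-1-iodo-3,3-dimethylpenta-1,4-dien-1-yl]-4,6-dimethyl-1,3-dioxane
Conditions: pyridinium p-toluenesulfonate (10 mol %), MgSO4, CH2Cl2, rt
Reagents that add atoms: (2S,4S)-pentane-2,4-diol 11, C[C@H](O)C[C@H](C)O
Why: Acid-catalysed acetalisation of the electron-poor enal with the C2-symmetric diol gives one acetal (the acetal carbon is not a stereocentre), and the mild dehydrating conditions should preserve the alkene geometry.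

Step 9
Reactants: 12 (4S,6S)-2-[(1E)-1-iodo-3,3-dimethylpenta-1,4-dien-1-yl]-4,6-dimethyl-1,3-dioxane
Product: 13 (2S,4S)-4-{[(1R,5S)-5-bromo-2-iodo-4,4-dimethylcyclohex-2-en-1-yl]oxy}pentan-2-ol
Conditions: TiBr4 (2.5 equiv), CH2Cl2, −78 °C; MeOH then water at −78 °C
Reagents that add atoms: titanium tetrabromide, Br[Ti](Br)(Br)Br
Why: TiBr4 coordinates the dioxane oxygen that has the axial methyl neighbour and weakens that C–O bond, giving a contact ion pair of an alkenyl oxocarbenium ion and a bromotitanate still bound to the auxiliary chain; the terminal CH2 of the vinyl group then attacks C1 opposite the leaving oxygen and bromide closes onto C3, a cation–olefin (Prins-type) cyclisation whose closest known relatives are the Lewis-acid cyclisations of hex-5-enal acetals to cis-3-halocyclohexyl ethers and the invertive openings of pentanediol acetals by π-nucleophiles. The one ring is closed in the 6-endo-trig mode at the vinyl group, with the C1=O+ bond exocyclic; 5-exo closure would require a primary cation. C1 (R) is controlled by the auxiliary, because substitution with inversion at the C–O bond next to the axial methyl group of the (4S,6S)-dioxane gives this configuration. C3 (S) is controlled relative to C1 by a chair-like transition state in which the alkoxy group is pseudo-equatorial and bromide adds antiperiplanar to the forming C1–C2 bond, that is equatorially and cis to the C1 oxygen. The step needs face selectivity at C1 (secured by the C2-symmetric diol), endo regioselectivity (secured by the cis arrangement of C1 and C4 on the C5=C6 bond and by the secondary-over-primary cation preference), cis-1,3 diastereoselectivity (secured by anti addition across the vinyl group) and bromide capture ahead of a methyl shift from C4 (favoured by −78 °C and the bromide-rich contact ion pair).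

Step 10
Reactants: 13 (2S,4S)-4-{[(1R,5S)-5-bromo-2-iodo-4,4-dimethylcyclohex-2-en-1-yl]oxy}pentan-2-ol
Product: 14 (4S)-4-{[(1R,5S)-5-bromo-2-iodo-4,4-dimethylcyclohex-2-en-1-yl]oxy}pentan-2-one
Conditions: Dess–Martin periodinane, NaHCO3, CH2Cl2, 0 °C to rt
Reagents that add atoms: none
Why: Dess–Martin oxidation of the only free alcohol turns the auxiliary into a β-alkoxy ketone, the first half of the standard removal of a pentanediol auxiliary, under conditions that leave both halides alone.

Step 11
Reactants: 14 (4S)-4-{[(1R,5S)-5-bromo-2-iodo-4,4-dimethylcyclohex-2-en-1-yl]oxy}pentan-2-one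
Product: 15 (1R,5S)-5-bromo-2-iodo-4,4-dimethylcyclohex-2-en-1-ol
Conditions: dibenzylammonium trifluoroacetate (0.5 equiv), benzene, 50 °C
Reagents that add atoms: none
Why: Amine-salt-mediated β-elimination (retro-oxa-Michael, E1cB type) expels the C1 alkoxide from the β-alkoxy ketone without touching the C1–O bond, and the near-neutral medium should not eliminate HBr from C3.

Step 12
Reactants: 15 (1R,5S)-5-bromo-2-iodo-4,4-dimethylcyclohex-2-en-1-ol; 16 2-chloro-N-methoxy-N-methylacetamide
Product: 18 2-chloro-1-[(4S,6R)-4-bromo-6-hydroxy-3,3-dimethylcyclohex-1-en-1-yl]ethan-1-one, via alkenylmagnesium alkoxide 17 (not isolated)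
Conditions: i-PrMgCl·LiCl (2.3 equiv), THF, −20 °C to 0 °C; then 16 (1.5 equiv), −20 °C to 0 °C; cold aq. NH4Cl
Reagents that add atoms: 2-chloro-N-methoxy-N-methylacetamide 16, CON(C)C(=O)CCl
Why: After deprotonation of the alcohol, iodine–magnesium exchange at the alkenyl iodide gives an alkenylmagnesium species that is acylated by the Weinreb amide through a chelated tetrahedral intermediate, which prevents over-addition; the hindered secondary bromide is inert at this temperature.

Step 13
Reactants: 18 2-chloro-1-[(4S,6R)-4-bromo-6-hydroxy-3,3-dimethylcyclohex-1-en-1-yl]ethan-1-one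
Product: 19 (1R,5S)-5-bromo-2-(chloroacetyl)-4,4-dimethylcyclohex-2-en-1-yl acetate
Conditions: Ac2O, pyridine, DMAP (5 mol %), CH2Cl2, 0 °C
Reagents that add atoms: acetic anhydride, CC(=O)OC(C)=O
Why: DMAP-catalysed acetylation of the secondary allylic alcohol is fast at 0 °C, and short exposure keeps the chloromethyl ketone and the hindered enone β-carbon (next to C4) from reacting with the amine bases.

Step 14
Reactants: 19 (1R,5S)-5-bromo-2-(chloroacetyl)-4,4-dimethylcyclohex-2-en-1-yl acetate
Product: 20 (1R,5S)-5-bromo-2-[(1S)-2-chloro-1-hydroxyethyl]-4,4-dimethylcyclohex-2-en-1-yl acetate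
Conditions: (S)-2-methyl-CBS-oxazaborolidine (20 mol %), catecholborane (1.5 equiv), toluene, −78 °C; MeOH quench, pH 7 buffer
Reagents that add atoms: none
Why: In the Corey–Bakshi–Shibata reduction the substituted alkenyl group acts as the large and CH2Cl as the small substituent, so the (S)-catalyst should deliver hydride with the same facial sense as for chloroacetophenone and give the (7S)-chlorohydrin, while catecholborane at −78 °C avoids conjugate reduction and spares the acetate.

Step 15
Reactants: 20 (1R,5S)-5-bromo-2-[(1S)-2-chloro-1-hydroxyethyl]-4,4-dimethylcyclohex-2-en-1-yl acetate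
Product: 21 (1R,5S)-5-bromo-2-[(1R)-1-bromo-2-chloroethyl]-4,4-dimethylcyclohex-2-en-1-yl acetate
Conditions: PPh3 (1.5 equiv), CBr4 (1.5 equiv), CH2Cl2, −20 °C to 0 °C
Reagents that add atoms: carbon tetrabromide, BrC(Br)(Br)Br
Why: In the Appel reaction bromide displaces the alkoxyphosphonium group by SN2 with inversion, turning the (7S)-alcohol into the (7R)-bromide; SN2′ attack at C5 is blocked by the adjacent quaternary C4 and ionisation at C7 is disfavoured by the β-chlorine.

**Compound list**

1 | 2,2-dimethylbut-3-en-1-ol | OCC(C)(C)C=C | starting material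
2 | 2,2-dimethylbut-3-enal | O=CC(C)(C)C=C | intermediate
3 | 1,1-dibromo-3,3-dimethylpenta-1,4-diene | BrC(Br)=CC(C)(C)C=C | intermediate
4 | methyl chloroformate | COC(Cl)=O | starting material
5 | (3,3-dimethylpent-4-en-1-yn-1-yl)lithium | [Li]C#CC(C)(C)C=C | intermediate
6 | methyl 4,4-dimethylhex-5-en-2-ynoate | COC(=O)C#CC(C)(C)C=C | intermediate
7 | methyl (2E)-4,4-dimethyl-2-(tributylstannyl)hexa-2,5-dienoate | COC(=O)/C(=C\C(C)(C)C=C)[Sn](CCCC)(CCCC)CCCC | intermediate
8 | methyl (2E)-2-iodo-4,4-dimethylhexa-2,5-dienoate | COC(=O)/C(I)=C\C(C)(C)C=C | intermediate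
9 | (2E)-2-iodo-4,4-dimethylhexa-2,5-dien-1-ol | OC/C(I)=C\C(C)(C)C=C | intermediate
10 | (2E)-2-iodo-4,4-dimethylhexa-2,5-dienal | O=C/C(I)=C\C(C)(C)C=C | intermediate
11 | (2S,4S)-pentane-2,4-diol | C[C@H](O)C[C@H](C)O | starting material
12 | (4S,6S)-2-[(1E)-1-iodo-3,3-dimethylpenta-1,4-dien-1-yl]-4,6-dimethyl-1,3-dioxane | C[C@H]1C[C@H](C)OC(O1)/C(I)=C\C(C)(C)C=C | intermediate
13 | (2S,4S)-4-{[(1R,5S)-5-bromo-2-iodo-4,4-dimethylcyclohex-2-en-1-yl]oxy}pentan-2-ol | C[C@H](O)C[C@H](C)O[C@@H]1C[C@H](Br)C(C)(C)C=C1I | intermediate
14 | (4S)-4-{[(1R,5S)-5-bromo-2-iodo-4,4-dimethylcyclohex-2-en-1-yl]oxy}pentan-2-one | CC(=O)C[C@H](C)O[C@@H]1C[C@H](Br)C(C)(C)C=C1I | intermediate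
15 | (1R,5S)-5-bromo-2-iodo-4,4-dimethylcyclohex-2-en-1-ol | O[C@@H]1C[C@H](Br)C(C)(C)C=C1I | intermediate
16 | 2-chloro-N-methoxy-N-methylacetamide | CON(C)C(=O)CCl | starting material
17 | [(4S,6R)-4-bromo-6-(chloromagnesiooxy)-3,3-dimethylcyclohex-1-en-1-yl]magnesium chloride | Cl[Mg]O[C@@H]1C[C@H](Br)C(C)(C)C=C1[Mg]Cl | intermediate
18 | 2-chloro-1-[(4S,6R)-4-bromo-6-hydroxy-3,3-dimethylcyclohex-1-en-1-yl]ethan-1-one | O[C@@H]1C[C@H](Br)C(C)(C)C=C1C(=O)CCl | intermediate
19 | (1R,5S)-5-bromo-2-(chloroacetyl)-4,4-dimethylcyclohex-2-en-1-yl acetate | CC(=O)O[C@@H]1C[C@H](Br)C(C)(C)C=C1C(=O)CCl | intermediate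
20 | (1R,5S)-5-bromo-2-[(1S)-2-chloro-1-hydroxyethyl]-4,4-dimethylcyclohex-2-en-1-yl acetate | CC(=O)O[C@@H]1C[C@H](Br)C(C)(C)C=C1[C@H](O)CCl | intermediate
21 | (1R,5S)-5-bromo-2-[(1R)-1-bromo-2-chloroethyl]-4,4-dimethylcyclohex-2-en-1-yl acetate | CC(=O)O[C@@H]1C[C@H](Br)C(C)(C)C=C1[C@@H](Br)CCl | target

**Step count and risks**

Total step count: 15. Longest linear sequence: 15 steps (1 to 21).

Steps most likely to fail:

1. Step 9. Three processes could spoil it. Ionisation to a free oxocarbenium ion before ring closure would erode the auxiliary's control at C1. Closure through the half-chair with a pseudo-axial alkoxy group (which relieves strain against the C6 iodine) would give the trans C1/C3 isomer. A 1,2-methyl shift from C4 to the C3 cation could outrun bromide capture. Fallback (sets out from 10, returns at 15): the aldehyde 10 would be cyclised directly with TiBr4 in CH2Cl2 at −78 °C. Here bromide is handed from the titanium alkoxide formed at C1 to the same ring face, which should enforce the cis relationship and shorten the cation lifetime, giving racemic cis-5-bromo-2-iodo-4,4-dimethylcyclohex-2-en-1-ol F1. Kinetic resolution with vinyl acetate and Candida antarctica lipase B should, by Kazlauskas' rule, acetylate the (1R) enantiomer to (1R,5S)-5-bromo-2-iodo-4,4-dimethylcyclohex-2-en-1-yl acetate F2 and leave (1S,5R)-5-bromo-2-iodo-4,4-dimethylcyclohex-2-en-1-ol F3 behind. Methanolysis of F2 (K2CO3, MeOH, 0 °C) would return 15.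

2. Step 12. The iodine–magnesium exchange may be sluggish on the electron-rich magnesium alkoxide, the alkenylmagnesium may be protonated instead of acylated, or it may attack the chloride-bearing carbon of the amide. Fallback (sets out from 15, returns at 18): the polarity is reversed. Methoxycarbonylation of the alkenyl iodide (Pd(OAc)2, PPh3, CO 1 atm, MeOH, Et3N, DMF, 50 °C) would give methyl (4S,6R)-4-bromo-6-hydroxy-3,3-dimethylcyclohex-1-ene-1-carboxylate F4. After deprotonation of the hydroxyl with one equivalent of MeLi, chloromethyllithium generated in situ from ICH2Cl and MeLi·LiBr at −78 °C would homologate the ester to the chloromethyl ketone 18.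

3. Step 15. The alkoxyphosphonium ion may collapse with partial retention, the C1 acetate may participate, or the allylic bromide may epimerise at C7 by degenerate bromide exchange. Fallback (sets out from 20, returns at 21): the route stops relying on one stereospecific event. Alcohol 20 would be converted (MsCl, Et3N, CH2Cl2, −20 °C) into (1R,5S)-5-bromo-2-[(1S)-2-chloro-1-(methanesulfonyloxy)ethyl]-4,4-dimethylcyclohex-2-en-1-yl acetate F5 and displaced with LiBr in THF. Since the C7 epimers are diastereomers, any (1R,5S)-5-bromo-2-[(1S)-1-bromo-2-chloroethyl]-4,4-dimethylcyclohex-2-en-1-yl acetate F6 would be separated by chromatography. F6 would then be re-equilibrated with Bu4NBr in acetonitrile and separated again, so that the material converges on 21.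

**Further compounds**

F1 | step 9 | rac-(1R,5S)-5-bromo-2-iodo-4,4-dimethylcyclohex-2-en-1-ol | O[C@@H]1C[C@H](Br)C(C)(C)C=C1I.O[C@H]1C[C@@H](Br)C(C)(C)C=C1I
F2 | step 9 | (1R,5S)-5-bromo-2-iodo-4,4-dimethylcyclohex-2-en-1-yl acetate | CC(=O)O[C@@H]1C[C@H](Br)C(C)(C)C=C1I
F3 | step 9 | (1S,5R)-5-bromo-2-iodo-4,4-dimethylcyclohex-2-en-1-ol | O[C@H]1C[C@@H](Br)C(C)(C)C=C1I
F4 | step 12 | methyl (4S,6R)-4-bromo-6-hydroxy-3,3-dimethylcyclohex-1-ene-1-carboxylate | O[C@@H]1C[C@H](Br)C(C)(C)C=C1C(=O)OC
F5 | step 15 | (1R,5S)-5-bromo-2-[(1S)-2-chloro-1-(methanesulfonyloxy)ethyl]-4,4-dimethylcyclohex-2-en-1-yl acetate | CC(=O)O[C@@H]1C[C@H](Br)C(C)(C)C=C1[C@H](OS(C)(=O)=O)CCl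
F6 | step 15 | (1R,5S)-5-bromo-2-[(1S)-1-bromo-2-chloroethyl]-4,4-dimethylcyclohex-2-en-1-yl acetate | CC(=O)O[C@@H]1C[C@H](Br)C(C)(C)C=C1[C@H](Br)CCl
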